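**Retrosynthetic overview**
1. Pakyonol (rings A–D) ⇐ O-methylation and one global hydrogenolysis (one ArBr, two ArCl, OBn) of a halogen-coded macrocyclic phenol.
2. Key disconnection: the ring A–O–ring B diaryl ether, closed as the only ring-forming event (20-membered ring) by oxidative phenol coupling of an open bis(bibenzyl) bisphenol. This is the phenol coupling by which liverworts join lunularin units, run with ring A as 2,6-dibromophenol (oxidised partner) and ring B as 2,6-dichlorophenol (oxygen nucleophile).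
3. Open bisphenol ⇐ two B-alkyl Suzuki couplings on a ring C–O–ring D core: 4-acetoxystyrene onto the ring D bromide, 4-bromo-2,6-dichlorophenol onto the ring C vinyl group; ring A is brominated last.
4. Core ⇐ SNAr of 3-bromophenol on 3-(benzyloxy)-4-fluorobenzaldehyde, then Wittig methylenation.
5. Ring order: all four benzene rings are bought; the macrocycle is the single ring formed (step 6).

Assumption: pakyonol has no stereocentre and no configurationally stable axis or plane, so the SMILES describes one achiral compound and no enantiocontrol is needed; 3-(benzyloxy)-4-fluorobenzaldehyde is taken as a catalogue item.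

Ring labels: ring A = ring that ends with OMe; ring B = para-phenylene ring; ring C = ring that ends with the free OH; ring D = meta-phenylene ring.

**Route**

Step 1
Reactants: 1 3-(benzyloxy)-4-fluorobenzaldehyde; 2 3-bromophenol
Product: 3 3-(benzyloxy)-4-(3-bromophenoxy)benzaldehyde
Conditions: K2CO3, DMF, 120 °C
Reagents that add atoms: none
Why: SNAr (addition–elimination): the para-formyl group activates the C–F bond of 1 toward the phenoxide of 2 and the aryl bromide is inert, so the ring C–O–ring D ether forms with the benzyl-protected oxygen already ortho to it.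

Step 2
Reactants: 3 3-(benzyloxy)-4-(3-bromophenoxy)benzaldehyde
Product: 4 2-(benzyloxy)-1-(3-bromophenoxy)-4-ethenylbenzene
Conditions: Ph3PCH3Br, KOtBu, THF, 0 °C → rt
Reagents that add atoms: methyltriphenylphosphonium bromide, C[P+](c1ccccc1)(c1ccccc1)c1ccccc1.[Br-]
Why: Wittig methylenation of a non-enolisable aryl aldehyde turns the SNAr-activating formyl group into the vinyl handle for the ring B arm without touching the aryl bromide or the benzyl ether.

Step 3
Reactants: 4 2-(benzyloxy)-1-(3-bromophenoxy)-4-ethenylbenzene; 5 4-ethenylphenyl acetate (4-acetoxystyrene)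
Product: 8 4-(2-{3-[2-(benzyloxy)-4-ethenylphenoxy]phenyl}ethyl)phenol, via alkylborane 6 (not isolated), via aryl acetate 7 (not isolated)
Conditions: 5, 9-BBN (slightly less than 5), THF, 0 °C → rt; then 4, PdCl2(dppf), aq. K3PO4, DMF–THF, 60 °C; then K2CO3, MeOH, rt
Reagents that add atoms: none
Why: anti-Markovnikov hydroboration of styrene 5 and B-alkyl Suzuki–Miyaura coupling at the only C–Br bond build the ring A–CH2CH2–ring D bibenzyl directly at the saturated level (no B–H is left to attack the vinyl group of 4), and methanolysis of the acetate frees the ring A phenol.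

Step 4
Reactants: 8 4-(2-{3-[2-(benzyloxy)-4-ethenylphenoxy]phenyl}ethyl)phenol; 9 4-bromo-2,6-dichlorophenol
Product: 11 4-[2-(3-(benzyloxy)-4-{3-[2-(4-hydroxyphenyl)ethyl]phenoxy}phenyl)ethyl]-2,6-dichlorophenol, via bis-borane 10 (not isolated)
Conditions: 8, 9-BBN (2.2 equiv), THF, rt; then 9, PdCl2(dppf), aq. K3PO4, DMF–THF, 70 °C
Reagents that add atoms: none
Why: hydroboration of the ring C styrene (one further equivalent of 9-BBN sits on the ring A phenol as a borinate that the aqueous base releases) followed by B-alkyl Suzuki–Miyaura coupling at C–Br, with the C–Cl bonds inert to this catalyst, delivers ring B already coded as a 2,6-dichlorophenol.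

Step 5
Reactants: 11 4-[2-(3-(benzyloxy)-4-{3-[2-(4-hydroxyphenyl)ethyl]phenoxy}phenyl)ethyl]-2,6-dichlorophenol
Product: 12 2,6-dibromo-4-[2-(3-{2-(benzyloxy)-4-[2-(3,5-dichloro-4-hydroxyphenyl)ethyl]phenoxy}phenyl)ethyl]phenol
Conditions: NBS (2.05 equiv), iPr2NH (0.2 equiv), CH2Cl2, 0 °C
Reagents that add atoms: N-bromosuccinimide, O=C1CCC(=O)N1Br
Why: amine-catalysed ortho-bromination of a phenol (electrophilic aromatic substitution): ring A is the only phenol with free ortho positions (ring B is blocked by two Cl and its alkyl chain, rings C and D are only ethers), and any stray halogen on an ether ring is removed in step 8.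

Step 6
Reactants: 12 2,6-dibromo-4-[2-(3-{2-(benzyloxy)-4-[2-(3,5-dichloro-4-hydroxyphenyl)ethyl]phenoxy}phenyl)ethyl]phenol
Product: 14 macrocyclic phenol (pakyonol skeleton with ring A OH flanked by Br and the ring B oxygen, ring B with two Cl ortho to that oxygen, ring C OBn), via dienone 13 (not isolated)
Conditions: Tl(NO3)3·3H2O (2.5 equiv), MeOH–THF, 1 mM, −20 → 0 °C; then Zn, AcOH, rt
Reagents that add atoms: none
Why: Yamamura-type oxidative coupling of ortho-halophenols with trivalent thallium: the dibromophenol (ring A) is oxidised in preference to the dichlorophenol, the ring B oxygen (its ortho carbons blocked, so only O-attack) displaces one ortho bromine and methanol caps the para carbon to give quinol ether 13 (its one stereocentre racemic and transient), and Zn/AcOH re-aromatises ring A to close the achiral 20-membered diaryl ether.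

Step 7
Reactants: 14 macrocyclic phenol
Product: 15 macrocyclic methyl ether (ring A OMe flanked by Br and the ring B oxygen)
Conditions: MeI, K2CO3, DMF, rt
Reagents that add atoms: iodomethane, CI
Why: Williamson O-methylation of the only free phenol (the ring C oxygen is still benzylated, the ring B oxygen is now the ether) fixes the ring A methoxy group.

Step 8
Reactants: 15 macrocyclic methyl ether
Product: 16 pakyonol
Conditions: H2 (3 atm), Pd(OH)2/C, NaOAc, MeOH–THF, rt
Reagents that add atoms: none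
Why: catalytic hydrogenolysis removes the three coding halogens (hydrodehalogenation buffered by NaOAc) and the benzyl ether in one operation while diaryl and methyl ethers survive, giving achiral pakyonol with no stereocentre to set.

**Compound list**
1 | 3-(benzyloxy)-4-fluorobenzaldehyde | O=Cc1ccc(F)c(OCc2ccccc2)c1 | starting material
2 | 3-bromophenol | Oc1cccc(Br)c1 | starting material
3 | 3-(benzyloxy)-4-(3-bromophenoxy)benzaldehyde | O=Cc1ccc(Oc2cccc(Br)c2)c(OCc2ccccc2)c1 | intermediate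
4 | 2-(benzyloxy)-1-(3-bromophenoxy)-4-ethenylbenzene | C=Cc1ccc(Oc2cccc(Br)c2)c(OCc2ccccc2)c1 | intermediate
5 | 4-ethenylphenyl acetate | CC(=O)Oc1ccc(C=C)cc1 | starting material
6 | 4-[2-(9-borabicyclo[3.3.1]nonan-9-yl)ethyl]phenyl acetate | CC(=O)Oc1ccc(CCB2C3CCCC2CCC3)cc1 | intermediate (not isolated)
7 | 4-(2-{3-[2-(benzyloxy)-4-ethenylphenoxy]phenyl}ethyl)phenyl acetate | CC(=O)Oc1ccc(CCc2cccc(Oc3ccc(C=C)cc3OCc3ccccc3)c2)cc1 | intermediate (not isolated)
8 | 4-(2-{3-[2-(benzyloxy)-4-ethenylphenoxy]phenyl}ethyl)phenol | Oc1ccc(CCc2cccc(Oc3ccc(C=C)cc3OCc3ccccc3)c2)cc1 | intermediate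
9 | 4-bromo-2,6-dichlorophenol | Oc1c(Cl)cc(Br)cc1Cl | starting material
10 | bis-borane of 8 (ring A O–9-BBN borinate, ring C CH2CH2–9-BBN) | B1(Oc2ccc(CCc3cccc(Oc4ccc(CCB5C6CCCC5CCC6)cc4OCc4ccccc4)c3)cc2)C2CCCC1CCC2 | intermediate (not isolated)
11 | 4-[2-(3-(benzyloxy)-4-{3-[2-(4-hydroxyphenyl)ethyl]phenoxy}phenyl)ethyl]-2,6-dichlorophenol | Oc1ccc(CCc2cccc(Oc3ccc(CCc4cc(Cl)c(O)c(Cl)c4)cc3OCc3ccccc3)c2)cc1 | intermediate
12 | 2,6-dibromo-4-[2-(3-{2-(benzyloxy)-4-[2-(3,5-dichloro-4-hydroxyphenyl)ethyl]phenoxy}phenyl)ethyl]phenol | Oc1c(Br)cc(CCc2cccc(Oc3ccc(CCc4cc(Cl)c(O)c(Cl)c4)cc3OCc3ccccc3)c2)cc1Br | intermediate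
13 | macrocyclic 2-aryloxy-6-bromo-4-methoxycyclohexa-2,5-dienone (quinol methyl ether of ring A; racemic) | O=C1C(Br)=CC2(OC)C=C1Oc1c(Cl)cc(cc1Cl)CCc1ccc(c(OCc3ccccc3)c1)Oc1cccc(c1)CC2 | intermediate (not isolated)
14 | macrocyclic phenol (ring A: OH, Br; ring B: 2 Cl; ring C: OBn) | Oc1c(Br)cc2cc1Oc1c(Cl)cc(cc1Cl)CCc1ccc(c(OCc3ccccc3)c1)Oc1cccc(c1)CC2 | intermediate
15 | macrocyclic methyl ether (ring A: OMe, Br; ring B: 2 Cl; ring C: OBn) | COc1c(Br)cc2cc1Oc1c(Cl)cc(cc1Cl)CCc1ccc(c(OCc3ccccc3)c1)Oc1cccc(c1)CC2 | intermediate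
16 | pakyonol (achiral) | COc1ccc2cc1Oc1ccc(cc1)CCc1ccc(c(O)c1)Oc1cccc(c1)CC2 | target

**Totals**
Total step count: 8. Longest linear sequence: 8 steps (1 → 16; 2, 5 and 9 enter directly).

**Three steps most likely to fail, with fallbacks**

Step 6 (oxidative macrocyclisation). The 20-membered closure competes with oligomerisation and with simple para-trapping by methanol; the latter only returns 12 after the Zn reduction, so that material can be recycled. Fallback, setting out from 8 and returning at 16: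
- NBS (1.0 equiv), iPr2NH cat., CH2Cl2, −20 °C gives 2-bromo-4-(2-{3-[2-(benzyloxy)-4-ethenylphenoxy]phenyl}ethyl)phenol F1.
- MeI, K2CO3 gives 2-(benzyloxy)-1-{3-[2-(3-bromo-4-methoxyphenyl)ethyl]phenoxy}-4-ethenylbenzene F2.
- 9-BBN gives the B-alkyl-9-BBN adduct F3, coupled in the same flask with 4-iodophenol (PdCl2(dppf), K3PO4; C–I reacts before the hindered C–Br) to 4-[2-(3-(benzyloxy)-4-{3-[2-(3-bromo-4-methoxyphenyl)ethyl]phenoxy}phenyl)ethyl]phenol F4.
- High-dilution intramolecular Ullmann etherification (CuI, N,N-dimethylglycine, Cs2CO3, dioxane, 100 °C) closes the ring A–O–ring B ether to O-benzylpakyonol F5.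
- H2, Pd/C removes the benzyl group and rejoins the route at 16.

Step 4 (B-alkyl Suzuki coupling onto an electron-rich bromophenoxide in the presence of free phenols). Fallback, setting out from 3 and returning at 11, in which the ring B arm is built first by olefination and the Suzuki electrophile becomes a neutral aryl bromide:
- 4-Hydroxybenzyl alcohol and triphenylphosphine hydrobromide give (4-hydroxybenzyl)triphenylphosphonium bromide F6.
- Its ylide (KOtBu, 2.2 equiv) and 3 give 4-{2-[3-(benzyloxy)-4-(3-bromophenoxy)phenyl]ethenyl}phenol F7 (E/Z mixture).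
- Diimide (TsNHNH2, NaOAc, THF–H2O, reflux) gives 4-{2-[3-(benzyloxy)-4-(3-bromophenoxy)phenyl]ethyl}phenol F8.
- SO2Cl2 (2.1 equiv), iBu2NH cat., toluene, 70 °C gives 4-{2-[3-(benzyloxy)-4-(3-bromophenoxy)phenyl]ethyl}-2,6-dichlorophenol F9.
- B-alkyl Suzuki coupling of F9 with alkylborane 6 (PdCl2(dppf), K3PO4) gives 4-[2-(3-{2-(benzyloxy)-4-[2-(3,5-dichloro-4-hydroxyphenyl)ethyl]phenoxy}phenyl)ethyl]phenyl acetate F10.
- K2CO3, MeOH rejoins the route at 11.

Step 3 (B-alkyl Suzuki coupling beside a free styrene; Heck-type side reactions and premature acetate loss). Fallback, setting out from 3 and returning at 8, replacing hydroboration/Suzuki by Heck/hydrogenation before the methylenation: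
- Heck reaction of 3 with 5 (Pd(OAc)2, P(o-tol)3, NaOAc, DMF, 110 °C) gives 4-[(E)-2-{3-[2-(benzyloxy)-4-formylphenoxy]phenyl}ethenyl]phenyl acetate F11.
- H2 over Pd/C poisoned with Ph2S reduces only the alkene to 4-(2-{3-[2-(benzyloxy)-4-formylphenoxy]phenyl}ethyl)phenyl acetate F12.
- K2CO3, MeOH in the same flask gives 3-(benzyloxy)-4-{3-[2-(4-hydroxyphenyl)ethyl]phenoxy}benzaldehyde F13.
- Ph3P=CH2 (2.5 equiv) rejoins the route at 8.

**Further compounds**
F1 | step 6 | 2-bromo-4-(2-{3-[2-(benzyloxy)-4-ethenylphenoxy]phenyl}ethyl)phenol | Oc1ccc(CCc2cccc(Oc3ccc(C=C)cc3OCc3ccccc3)c2)cc1Br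
F2 | step 6 | 2-(benzyloxy)-1-{3-[2-(3-bromo-4-methoxyphenyl)ethyl]phenoxy}-4-ethenylbenzene | COc1ccc(CCc2cccc(Oc3ccc(C=C)cc3OCc3ccccc3)c2)cc1Br
F3 | step 6 | B-alkyl-9-BBN adduct of F2 | COc1ccc(CCc2cccc(Oc3ccc(CCB4C5CCCC4CCC5)cc3OCc3ccccc3)c2)cc1Br
F4 | step 6 | 4-[2-(3-(benzyloxy)-4-{3-[2-(3-bromo-4-methoxyphenyl)ethyl]phenoxy}phenyl)ethyl]phenol | COc1ccc(CCc2cccc(Oc3ccc(CCc4ccc(O)cc4)cc3OCc3ccccc3)c2)cc1Br
F5 | step 6 | O-benzylpakyonol | COc1ccc2cc1Oc1ccc(cc1)CCc1ccc(c(OCc3ccccc3)c1)Oc1cccc(c1)CC2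
F6 | step 4 | (4-hydroxybenzyl)triphenylphosphonium bromide | Oc1ccc(C[P+](c2ccccc2)(c2ccccc2)c2ccccc2)cc1.[Br-]
F7 | step 4 | 4-{2-[3-(benzyloxy)-4-(3-bromophenoxy)phenyl]ethenyl}phenol (E/Z mixture) | Oc1ccc(C=Cc2ccc(Oc3cccc(Br)c3)c(OCc3ccccc3)c2)cc1
F8 | step 4 | 4-{2-[3-(benzyloxy)-4-(3-bromophenoxy)phenyl]ethyl}phenol | Oc1ccc(CCc2ccc(Oc3cccc(Br)c3)c(OCc3ccccc3)c2)cc1
F9 | step 4 | 4-{2-[3-(benzyloxy)-4-(3-bromophenoxy)phenyl]ethyl}-2,6-dichlorophenol | Oc1c(Cl)cc(CCc2ccc(Oc3cccc(Br)c3)c(OCc3ccccc3)c2)cc1Cl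
F10 | step 4 | 4-[2-(3-{2-(benzyloxy)-4-[2-(3,5-dichloro-4-hydroxyphenyl)ethyl]phenoxy}phenyl)ethyl]phenyl acetate | CC(=O)Oc1ccc(CCc2cccc(Oc3ccc(CCc4cc(Cl)c(O)c(Cl)c4)cc3OCc3ccccc3)c2)cc1
F11 | step 3 | 4-[(E)-2-{3-[2-(benzyloxy)-4-formylphenoxy]phenyl}ethenyl]phenyl acetate | CC(=O)Oc1ccc(/C=C/c2cccc(Oc3ccc(C=O)cc3OCc3ccccc3)c2)cc1
F12 | step 3 | 4-(2-{3-[2-(benzyloxy)-4-formylphenoxy]phenyl}ethyl)phenyl acetate | CC(=O)Oc1ccc(CCc2cccc(Oc3ccc(C=O)cc3OCc3ccccc3)c2)cc1
F13 | step 3 | 3-(benzyloxy)-4-{3-[2-(4-hydroxyphenyl)ethyl]phenoxy}benzaldehyde | Oc1ccc(CCc2cccc(Oc3ccc(C=O)cc3OCc3ccccc3)c2)cc1
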